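The rate constants come from no measurement; the flask was simulated.

What is left over of the nucleophile is our subject: how much of it stays free, and how much the acid holds.

electrophile 10 mM (fed, over 12 s); nucleophile 1.80 equiv; free base 3.00 equiv; time 3.0 min

    target ⇌ isomer of the product (K1 = 1.9, k1 = 0.049 s⁻¹)
    electrophile ⇌ dormant form (K2 = 1.7, k2 = 0.085 s⁻¹)
    nucleophile + acid set free ⇌ protonated nucleophile, settled at all times (K3 = 17000 L mol⁻¹)
    acid set free + free base ⇌ salt of the base, settled at all times (K4 = 7400 L mol⁻¹)
    acid set free → by-product carried off (k5 = 0.024 s⁻¹)
    electrophile + nucleophile → acid set free + target (k6 = 2.6 L mol⁻¹ s⁻¹)

* part of the electrophile that has reacted at 3.0 min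
* share of the unused nucleophile that is free and not bound as protonated nucleophile, at 3.0 min

- what has gone from electrophile into another species counts as reacted, even if it can come back
- run time (flask): 3.0 min

The electrophile is the limiting reagent, charged at less than the nucleophile. Call x the load: the acid set free so far, which equals target plus isomer of the product, since the isomer step neither takes nor gives acid.

First we take the main step by itself, with the feed counted at its midpoint, so the time is 174 s. The nucleophile excess is 8.00 mM, and second-order kinetics leave

electrophile = excess/(1.80·exp(2.6 L mol⁻¹ s⁻¹·excess·time) − 1) = 0.121 mM, so 98.8 % has reacted.

Next we add the dormant form. It relaxes in 0.0856 min, faster than the main step's 0.25 min, so electrophile and dormant form move as one pool. The rate constant falls to 0.963 L mol⁻¹ s⁻¹, the pool left is 1.36 mM, and x = 8.64 mM.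

Then we add the acid. Both takers feel the same free acid, so y = [protonated nucleophile]/[nucleophile] stands to [salt of the base]/[free base] as the grip, the ratio of their two binding constants, 2.30. With U the unused nucleophile, and the large [free base] corrected by x/2:

x = U·y/(1 + y) + [free base]·y/grip, and fr = 1/(1 + y).

This gives y = 0.495 and a free share of 66.9 %. The main step runs on free nucleophile, and in our reckoning its share goes from 1 before any acid is set free down to about this value, so we multiply the rate constant by the mean of the two:

pool left = 1.77 mM, x = 8.23 mM, y = 0.458.

Our reckoning therefore gives fr = 68.6 %, and c = 93.4 %, with the pool split by its equilibrium. The balance leaves out free acid, about 0.0269 mM, and acid carried off, about 0.112 mM with that free acid held over the whole time; each of them is small against x.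

The forecast gave 93 % reacted and 69 % free, holding that “The released acid is shared between the free base and the nucleophile”.

The simulation gives 93.2 % reacted and 69.3 % free.

In this flask at 3.00 min, the grip applied to the base side, 4.84 mM of salt of the base against 83.9 % of the charge still standing as free base, gives a free share of 69.3 %. The neighbour flask has 1.20 equiv of free base, its other charges and the time as in the recipe, and its target and isomer of the product give x = 7.73 mM. The same balance, with the same grip, gives y = 0.850, so a free share of 54.1 %. The simulation of that neighbour flask gives a free share of 56.1 %.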